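If the fall of free monomer in birch, the run of this very flask, is first order, one constant describes it: 74% left at 50.0 s reads as 0.006022 s⁻¹, and cedar, charged lower, read 0.005385 s⁻¹. The suspects are these: initiator takes a free monomer to begin a living end, a living end adds free monomer to its chain, and free monomer turns by itself into uncatalysed product.

| setting | birch | cedar | flask |
|---|---|---|---|
| free monomer | 2.1 M | 1.4 M | 2.1 M |
| initiator | 4.2 mM | 4.2 mM | 4.2 mM |
| remark | the very flask that is asked about, followed so far | run made earlier |  |
| time |  |  | 2.0 min |

- birch (time / s: monomer in chains / %, free monomer / %): 10.0: 0, 93; 15.0: 0, 93; 20.0: 0, 91; 30.0: 2, 85; 50.0: 2, 74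
- cedar (time / s: monomer in chains / %, free monomer / %): 10.0: 3, 93; 15.0: 1, 94; 25.0: 0, 87; 40.0: 1, 82; 60.0: 2, 70; 80.0: 6, 65

(each reading ± 1.5 percentage points)

- whether the average number of monomer units in a chain (chains begun, living or dead) reaches 70 by 2.0 min (no / yes)
- average number of monomer units in a chain (chains begun, living or dead) at 2.0 min

- the average divides the monomer in chains by the number of chains begun, living and dead together
- on the list of suspects stand: free monomer + living end -> monomer in chains + living end; free monomer + initiator -> living end + monomer in chains; free monomer -> uncatalysed product
- the earlier runs do not show the number of chains; that part of a forecast is a guess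

Both chain steps use free monomer, so I counted time by the monomer clock, the time weighted by the fraction of free monomer left, which is the fraction lost divided by that constant. For this flask it read 85.4 s at 2.0 min.

I solved both ends. If initiator begins every chain at once, each chain grows in proportion to the clock. If chains begin steadily, they have on average run half the clock. So at both ends the mean chain length, the number-average degree of polymerisation, is proportional to the clock, with a constant of proportion that holds the growth constant.

Monomer in chains goes as charge times clock squared at the slow end. Scaled that way, birch's 2% gave 7.83% at 2.0 min and cedar's 6% gave 16.3%. Their mean over the full initiator charge makes a length of 60.3. Length 70 is then passed if under 86.2% of the initiator has begun chains. Birch's 0% in chains at 20.0 s did not point to slow starting, since a start at once, scaled on the clock from its 2% at 50.0 s, gives 0.873% there, and a reading is good to 1.5 percentage points. The runs do not show the number of chains, so my yes was a guess on that share of the initiator.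

The forecast differed: no, with length 42, and it warned, “The number of chains is unseen, so this is a guess”.

The flask gave 137, so the answer was yes.

    free monomer + living end → monomer in chains + living end, rate k1*[living end]*[free monomer] (k = 1.42 M⁻¹ s⁻¹)
    free monomer + initiator → living end + monomer in chains (k = 0.00285 M⁻¹ s⁻¹)
    free monomer → uncatalysed product (k = 0.00525 s⁻¹)

Living ends stood at 0.00167 M at 2.00 min, with 60% of the initiator left. On the clock, the flask's length ran at 1.60 s⁻¹. At 0.853 min the clock read 44.1 s, which makes 70.7, and the flask reached 70 at 0.853 min.

The runs stem from a simulated flask for an exercise, noise included.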